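## Analysis of the target

The target is a 2‑hydroxychroman‑4‑one (ring A aromatic, ring B the oxygen heterocycle) whose C2 is joined through one methylene to ring C, a 4,6‑dihydroxybenzoic acid. Ring A carries a heptyl chain at C5, peri to the C4 ketone, and a hydroxyl at C7. Unfolded, the skeleton is a linear aryl–CO–CH2–CO–CH2–aryl chain, and ring B is only the hemiketal that the C8a phenol forms with the C2 ketone of this 1,3‑diketone. The single stereocentre, C2 (R), is that hemiketal carbon: it bears O1, a free hydroxyl, C3 and the benzylic CH2, has no partner stereocentre, and can invert in solution by ring opening to the achiral diketone and reclosure. Several groups are sensitive: acid dehydrates C2–C3 to the chromone, the ring C carboxyl can trap the C2 ketone as an isocoumarin, strong base can cleave the 1,3‑diketone and exposes the two resorcinol rings to oxidation, and the dihydroxybenzoic acid can decarboxylate on heating. The synthesis is hard because the diketone must stay masked until the last bond‑changing step and be released without acid, and because no stereocentre set earlier can survive, so the (R) configuration has to be imposed on the finished, equilibrating hemiketal. The plan rests on ring C: its carboxyl at C6′ lies between the oxygenated C5′ and C1′, which carries the CH2–C2 unit. The parent 2,4‑dioxygenated benzoic acid therefore has exactly one free ortho C–H, and the atoms C6′(carboxyl)–O, C2, CH2 and C1′ are those of an isocoumarin whose lactone has been hydrolysed.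

## Retrosynthetic reasoning

**C2 configuration (20 ⇒ 19 ⇒ 18).** The free acid 20 is released from its ammonium salt 19, and 19 is traced to racemic hemiketal 18. Because C2 epimerises through the open diketo acid 17, the stereocentre is not disconnected into an asymmetric bond formation. It is settled last, by letting the two antipodes of 18 interconvert while one diastereomeric salt leaves solution. The forward operation has to combine fast ring‑chain equilibration with a clear solubility difference between the two salts.

**O1–C2 and five O–benzyl bonds (18 ⇒ 17 ⇒ 15).** Ring B is not built by a reaction of its own: it closes when the C8a phenol and the C2 ketone are both free. Cutting all benzyl–oxygen bonds at once, including the one on the C4 enol oxygen, leads back to the fully benzylated keto acid 15. The gain is that the diketone and the five hydroxyls appear together in one neutral, reductive step, with no acid present to drive dehydration.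

**Lactone C–O bond (15 ⇒ 16).** Keto acid 15 is an ortho‑(2‑oxoalkyl)benzoic acid, and its dehydrated cyclic form is isocoumarin 16. Going back to 16 ties the C2 ketone and the carboxyl into one neutral enol lactone that can be purified. The forward step is an alkaline lactone hydrolysis, which must leave the enol ether alone.

**C1′–CH2 and carboxyl O–C2 (16 ⇒ 3 + 14), the key disconnection.** Cutting here divides the molecule into two halves of similar size, acid 3 (ring C) and sulfoxonium ylide 14 (ring A with C1–C4 of the chain). Acid 3 has a single ortho C–H, so the carboxyl group can direct the bond formation without any pre‑installed halide or benzylic handle on ring C. The ylide carbon becomes the benzylic CH2 and the ylide carbonyl becomes C2. The forward reaction has to metalate that C–H, transfer the carbene carbon, and lactonise, all without disturbing the benzyl enol ether that masks C4.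

**Ylide C–acyl bond (14 ⇒ 11 + 12).** The ylide is cut between its carbanionic carbon and C2, giving β‑benzyloxy acrylic acid 11, activated as acid chloride 13, and the methylide derived from salt 12. Acylation of that methylide by acid chlorides is the standard entry to such ylides. The forward step only needs an activation of 11 that releases no strong acid.

**Enol ether through a ring (11 ⇒ 10 ⇒ 9 ⇒ 8).** An open‑chain β‑keto ester would benzylate on carbon and give mixed alkene geometry. Acid 11 is therefore traced, through phenoxide 10, to coumarin 9: the C2 carboxyl and the C8a oxygen of 11 are the two ends of a lactone. In the ring the C4 oxygen belongs to a vinylogous carboxylic acid (8), which etherifies on oxygen, and the ring fixes the (E) geometry in which the enol oxygen is trans to the C2 carbonyl. The forward steps are an O‑benzylation of 8 and an alkaline opening of 9 with capture of the phenoxide.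

**C2 carbon and ring A ketone (8 ⇒ 7 ⇒ 6 ⇒ 4).** Hydroxycoumarin 8 is cut at C2–C3 and C2–O1, the C2 carbon coming from a carbonate electrophile that joins the enolate and the phenoxide of hydroxy ketone 7. Ketone 7 comes from dihydroxy ketone 6 by benzylation of the unchelated hydroxyl, and 6 from 5‑heptylresorcinol 4 by ring acetylation at the position flanked by heptyl and hydroxyl (through iminium salt 5).

**Ring C acid (3 ⇒ 2 ⇒ 1).** Acid 3 is the saponification product of tribenzyl compound 2, made from 2,4‑dihydroxybenzoic acid 1.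

## Alternatives that were turned down

**Alternative 1:** Both bonds to C2 (benzylic CH2–C2 and C2–C3) are disconnected, with C2 supplied as a one‑carbon carbonyl unit. In the forward sense the enolate of methyl ketone A3 and benzylic bromide A2 would be joined under zerovalent palladium and a wide‑bite‑angle diphosphine in a carbonylating atmosphere to give open‑chain diketo ester A1, with no ring closed.
- For it: three simple pieces, two C–C bonds in one step, the correct oxidation level, and A1 would go to 18 by a single hydrogenolysis. On convergence and step count it is stronger than the chosen route.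
- Against it: the enolate of A3 can displace the bromide of A2 directly, without carbonyl insertion. A1 is more acidic than A3 and will quench the enolate or be acylated again. A1 is a free 1,3‑diketone that must be purified. A2 requires benzylic bromination on a very electron‑rich ring, where ring bromination competes.
- Comparison: the chosen route is longer, but its C–C bond can form at only one site, no direct‑alkylation pathway exists, and the diketone stays masked until the neutral last step. Both routes need the same final resolution.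

**Alternative 2:** The disconnection lies inside ring C, at C1′–C6′. Diketo‑dioxinone A5, which already contains rings A and B as a chromone, would be treated with an amine base and then acid. The dioxinone α‑carbon adds to the ketone that becomes C1′, and dehydration and enolisation aromatise ring C to give A4.
- For it: the substitution pattern of ring C is guaranteed by construction, ring C needs no benzyl groups, and no precious‑metal C–H step is required. On these points it is as strong or stronger.
- Against it: A4 is a chromone, the dehydrated form of ring B. Water must be put back across C2–C3 by alkaline opening to 17 while the dioxinone is also hydrolysed, both on a base‑sensitive diketone, and any acid returns the material to the chromone. A5 is a tetracarbonyl compound that needs a long linear assembly, and its chromone 2‑methylene is a second acidic site.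
- Comparison: the chosen route never passes through the chromone. It reaches the hemiketal from the open diketone under neutral conditions, from two aromatic building blocks.

**Alternative 3:** The O1–C2 bond is disconnected. Under a cinchona‑derived bifunctional squaramide, the C8a phenol of (E)‑β‑benzyloxy enone A7 would add to C2, closing ring B and setting C2 as the (R)‑benzyl ketal A6.
- For it: this is the only plan in which a catalyst sets C2, in a configurationally stable ketal that can be assayed and purified. On stereocontrol before deprotection it is stronger.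
- Against it: the adduct is a β‑alkoxy ketone that can lose its benzyloxy group to give the chromone or revert to A7. Enantiocontrol at a fully substituted, oxygen‑bearing β‑carbon is unproven. A7 carries the enol ether on C2 rather than C4 and is as laborious to make as 14. Most important, hydrogenolysis of A6 gives the free hemiketal, which equilibrates through 17, so the catalyst‑derived configuration is not secure in solution and a crystallisation is needed anyway.
- Comparison: the chosen route spends its key step on the C–C bond and decides the stereochemistry in the solid state of the final compound.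

Key step: step 9

Assumption: C2 is configurationally stable in the crystal but equilibrates through 17 in solution, so 20 is delivered as a crystalline solid and handled cold in solution.
Assumption: N,N‑dimethyl‑1‑phenylethylamine is used as the enantiomer whose salt with the (R)‑acid is the less soluble diastereomer.

## Route

**Step 1**
Reactants: 1 2,4‑dihydroxybenzoic acid
Product: 2 benzyl 2,4‑bis(benzyloxy)benzoate
Conditions: BnBr (3.3 equiv), K2CO3, DMF, 70 °C
Reagents that add atoms: benzyl bromide, BrCc1ccccc1
Why: Williamson alkylation of both phenoxides and the carboxylate; excess reagent and heat overcome the hydrogen‑bonded 2‑hydroxyl.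

**Step 2**
Reactants: 2 benzyl 2,4‑bis(benzyloxy)benzoate
Product: 3 2,4‑bis(benzyloxy)benzoic acid
Conditions: NaOH (aq), THF–MeOH, 65 °C; then 1 M HCl
Reagents that add atoms: sodium hydroxide, [Na+].[OH-]
Why: Ester saponification; aryl benzyl ethers are inert to hydroxide.

**Step 3**
Reactants: 4 5‑heptylresorcinol
Product: 6 1‑(2,4‑dihydroxy‑6‑heptylphenyl)ethan‑1‑one, via ketiminium chloride 5 (not isolated)
Conditions: MeCN, ZnCl2, HCl (g), Et2O, 0 °C; then H2O, 100 °C
Reagents that add atoms: acetonitrile, CC#N; hydrogen chloride, Cl; water, O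
Why: Hoesch acylation; the nitrilium electrophile should attack the position para to one hydroxyl and ortho to the other, as in the orcinol series, the site between the two hydroxyls being more hindered. Hydrolysis of iminium salt 5 gives the methyl ketone.

**Step 4**
Reactants: 6 1‑(2,4‑dihydroxy‑6‑heptylphenyl)ethan‑1‑one
Product: 7 1‑[4‑(benzyloxy)‑2‑heptyl‑6‑hydroxyphenyl]ethan‑1‑one
Conditions: BnBr (1.05 equiv), K2CO3, acetone, 56 °C
Reagents that add atoms: benzyl bromide, BrCc1ccccc1
Why: Williamson alkylation; the hydroxyl ortho to the ketone is held in a hydrogen bond and is much less nucleophilic, so one equivalent of reagent should go to the para hydroxyl.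

**Step 5**
Reactants: 7 1‑[4‑(benzyloxy)‑2‑heptyl‑6‑hydroxyphenyl]ethan‑1‑one
Product: 8 7‑(benzyloxy)‑5‑heptyl‑4‑hydroxy‑2H‑chromen‑2‑one
Conditions: NaH, (EtO)2CO, toluene, 110 °C; then 1 M HCl, 0 °C
Reagents that add atoms: diethyl carbonate, CCOC(=O)OCC
Why: Claisen acylation of the ketone enolate by the carbonate followed by lactonisation of the phenoxide onto the new ester, the classical route from 2‑hydroxyacetophenones to 4‑hydroxycoumarins. The product is held as its stabilised anion until acidification.

**Step 6**
Reactants: 8 7‑(benzyloxy)‑5‑heptyl‑4‑hydroxy‑2H‑chromen‑2‑one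
Product: 9 4,7‑bis(benzyloxy)‑5‑heptyl‑2H‑chromen‑2‑one
Conditions: BnOH, PPh3, DIAD, THF, 0 → 20 °C
Reagents that add atoms: benzyl alcohol, OCc1ccccc1
Why: Mitsunobu etherification; the 4‑hydroxycoumarin is a vinylogous carboxylic acid, acidic enough for the betaine, and should alkylate on the C4 oxygen and not on C3. The lactone ring fixes the enol ether with its oxygen trans to the C2 carbonyl.

**Step 7**
Reactants: 9 4,7‑bis(benzyloxy)‑5‑heptyl‑2H‑chromen‑2‑one
Product: 11 (2E)‑3‑(benzyloxy)‑3‑[2,4‑bis(benzyloxy)‑6‑heptylphenyl]prop‑2‑enoic acid, via ring‑opened dipotassium salt 10 (not isolated)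
Conditions: KOH, DMSO–H2O, 60 °C; BnBr, 20 °C; KOH (aq), 50 °C; then cold dilute HCl to pH 4
Reagents that add atoms: potassium hydroxide, [K+].[OH-]; benzyl bromide, BrCc1ccccc1
Why: Alkaline hydrolysis of the coumarin lactone at the C2 carbonyl (the coumarin to coumarinate opening) gives dianion 10, whose phenoxide is capped by Williamson benzylation so that it cannot re‑lactonise; any benzyl ester formed is saponified in the same flask. The ring geometry is carried into the open acid, and the enol ether is stable to base.

**Step 8**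
Reactants: 11 (2E)‑3‑(benzyloxy)‑3‑[2,4‑bis(benzyloxy)‑6‑heptylphenyl]prop‑2‑enoic acid; 12 trimethylsulfoxonium iodide
Product: 14 dimethylsulfoxonium (3E)‑4‑(benzyloxy)‑4‑[2,4‑bis(benzyloxy)‑6‑heptylphenyl]‑2‑oxobut‑3‑en‑1‑ylide, via acid chloride 13 (not isolated)
Conditions: 12 (3.2 equiv), KOtBu (3.0 equiv), THF, 65 °C then 0 °C; 11 with Me2C=C(Cl)NMe2, CH2Cl2, 0 °C, added to the methylide, 0 → 20 °C
Reagents that add atoms: 1‑chloro‑N,N,2‑trimethylprop‑1‑en‑1‑amine, CC(C)=C(Cl)N(C)C (its chlorine is found in 13 only)
Why: The α‑chloroenamine makes the acid chloride without releasing HCl, which would cleave the enol ether. Acylation of dimethylsulfoxonium methylide by an acid chloride is the standard route to β‑keto sulfoxonium ylides, a second equivalent of methylide deprotonating the acylsulfoxonium salt. Attack at the acyl chloride should outrun conjugate addition to the hindered, donor‑substituted β‑carbon.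

**Step 9**
Reactants: 3 2,4‑bis(benzyloxy)benzoic acid; 14 dimethylsulfoxonium (3E)‑4‑(benzyloxy)‑4‑[2,4‑bis(benzyloxy)‑6‑heptylphenyl]‑2‑oxobut‑3‑en‑1‑ylide
Product: 16 6,8‑bis(benzyloxy)‑3‑{(E)‑2‑(benzyloxy)‑2‑[2,4‑bis(benzyloxy)‑6‑heptylphenyl]ethenyl}‑1H‑isochromen‑1‑one, via keto acid 15 (not isolated)
Conditions: 3 (1.0 equiv), 14 (1.3 equiv), [Cp*RhCl2]2 (4 mol %), AgSbF6 (16 mol %), NaOAc (1 equiv), ClCH2CH2Cl, 80 °C, argon
Reagents that add atoms: none
Why: Acetate‑assisted concerted metalation–deprotonation of the rhodium carboxylate of 3 at C6, its only ortho C–H (the other ortho position carries a benzyloxy group), gives a five‑membered rhodacycle of trivalent rhodium. The ylide carbon of 14 binds to rhodium and loses dimethyl sulfoxide to give a rhodium carbene, into which the aryl group migrates; protonation of the resulting rhodium enolate releases keto acid 15 and returns the catalyst. The carboxyl oxygen of 15 then adds to the new C2 ketone in a 6‑exo‑trig closure and the lactol loses water, helped by conjugation of the enol lactone with the enol ether, to give isocoumarin 16. The closest known reaction type is the Cp*Rh‑catalysed annulation of benzoic acids with α‑carbonyl sulfoxonium ylides to 3‑substituted isocoumarins. No stereocentre is formed; the (E) enol ether is a spectator, and its geometry keeps the enol oxygen on the far side of the carbene carbon, so an oxonium ylide cannot form. Site selectivity on ring C is secured by the substitution pattern of 3, and the buffered, non‑protic medium is chosen to spare the acid‑labile benzyl enol ether. Any 15 that has not lactonised is not lost, since it is the product of step 10.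

**Step 10**
Reactants: 16 6,8‑bis(benzyloxy)‑3‑{(E)‑2‑(benzyloxy)‑2‑[2,4‑bis(benzyloxy)‑6‑heptylphenyl]ethenyl}‑1H‑isochromen‑1‑one
Product: 15 2,4‑bis(benzyloxy)‑6‑{(3E)‑4‑(benzyloxy)‑4‑[2,4‑bis(benzyloxy)‑6‑heptylphenyl]‑2‑oxobut‑3‑en‑1‑yl}benzoic acid
Conditions: LiOH (aq), THF, 40 °C; then cold dilute HCl to pH 4–5, 0 °C
Reagents that add atoms: lithium hydroxide, [Li+].[OH-]
Why: Enol lactone hydrolysis; hydroxide adds to the C1 carbonyl and the enolate leaving group becomes the C2 ketone. The benzyl enol ether, whose β‑carbon is shielded by the 2,6‑disubstituted ring, and the aryl benzyl ethers should survive, and cold, mild acidification avoids re‑lactonisation.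

**Step 11**
Reactants: 15 2,4‑bis(benzyloxy)‑6‑{(3E)‑4‑(benzyloxy)‑4‑[2,4‑bis(benzyloxy)‑6‑heptylphenyl]‑2‑oxobut‑3‑en‑1‑yl}benzoic acid
Product: 18 rac‑2‑[(5‑heptyl‑2,7‑dihydroxy‑4‑oxo‑3,4‑dihydro‑2H‑chromen‑2‑yl)methyl]‑4,6‑dihydroxybenzoic acid, via open diketo acid 17 (not isolated)
Conditions: H2 (1 atm), 10% Pd/C, EtOAc–THF, 20 °C; filtered and concentrated below 30 °C
Reagents that add atoms: none
Why: Hydrogenolysis of the four aryl benzyl ethers and of the vinylogous benzyl ester (O–CH2Ph cleavage, as with benzyl tetronates); the freed enol becomes the C4 ketone, giving 17. The C8a phenol of 17 then adds to the C2 ketone (6‑exo‑trig hemiketalisation) to give 18 as the racemate, and the neutral medium should avoid dehydration to the chromone.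

**Step 12**
Reactants: 18 rac‑2‑[(5‑heptyl‑2,7‑dihydroxy‑4‑oxo‑3,4‑dihydro‑2H‑chromen‑2‑yl)methyl]‑4,6‑dihydroxybenzoic acid
Product: 19 N,N‑dimethyl‑1‑phenylethan‑1‑aminium 2‑{[(2R)‑5‑heptyl‑2,7‑dihydroxy‑4‑oxo‑3,4‑dihydro‑2H‑chromen‑2‑yl]methyl}‑4,6‑dihydroxybenzoate
Conditions: PhCH(Me)NMe2 (1.0 equiv, the hand that crystallises with the (R)‑acid), MeCN–iPrOAc, 40 → 5 °C, seeded slurry aged under argon
Reagents that add atoms: N,N‑dimethyl‑1‑phenylethylamine, CC(N(C)C)c1ccccc1
Why: Proposed new method: the hemiketal carbon epimerises in solution by ring opening to diketo acid 17, catalysed by the ammonium carboxylate buffer, while the less soluble diastereomeric salt (that of the (R)‑acid, by choice of the amine enantiomer) crystallises, so the equilibrium drains into one diastereomer and C2 is set under lattice control; the closest known reaction type is the crystallisation‑induced diastereomer transformation of lactols, hemiaminals and epimerisable acids as chiral amine salts, and a tertiary amine is used so that no enaminone can form with the diketone tautomer.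

**Step 13**
Reactants: 19 N,N‑dimethyl‑1‑phenylethan‑1‑aminium 2‑{[(2R)‑5‑heptyl‑2,7‑dihydroxy‑4‑oxo‑3,4‑dihydro‑2H‑chromen‑2‑yl]methyl}‑4,6‑dihydroxybenzoate
Product: 20 2‑{[(2R)‑5‑heptyl‑2,7‑dihydroxy‑4‑oxo‑3,4‑dihydro‑2H‑chromen‑2‑yl]methyl}‑4,6‑dihydroxybenzoic acid
Conditions: 0.5 M HCl (1.05 equiv), EtOAc, 0 °C, brief contact; dried, concentrated cold, crystallised from EtOAc–heptane at −20 °C
Reagents that add atoms: none
Why: Acid–base partition; the carboxylate is protonated and the tertiary amine stays in the aqueous phase. Short contact at 0 °C and immediate crystallisation should limit ring‑opening epimerisation, so the configuration set in step 12 is kept.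

## Compound list

1 | 2,4‑dihydroxybenzoic acid | OC(=O)c1ccc(O)cc1O | starting material
2 | benzyl 2,4‑bis(benzyloxy)benzoate | O=C(OCc1ccccc1)c1ccc(OCc2ccccc2)cc1OCc1ccccc1 | intermediate
3 | 2,4‑bis(benzyloxy)benzoic acid | OC(=O)c1ccc(OCc2ccccc2)cc1OCc1ccccc1 | intermediate
4 | 5‑heptylresorcinol | CCCCCCCc1cc(O)cc(O)c1 | starting material
5 | 1‑(2,4‑dihydroxy‑6‑heptylphenyl)ethan‑1‑iminium chloride | CCCCCCCc1cc(O)cc(O)c1C(C)=[NH2+].[Cl-] | intermediate
6 | 1‑(2,4‑dihydroxy‑6‑heptylphenyl)ethan‑1‑one | CCCCCCCc1cc(O)cc(O)c1C(C)=O | intermediate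
7 | 1‑[4‑(benzyloxy)‑2‑heptyl‑6‑hydroxyphenyl]ethan‑1‑one | CCCCCCCc1cc(OCc2ccccc2)cc(O)c1C(C)=O | intermediate
8 | 7‑(benzyloxy)‑5‑heptyl‑4‑hydroxy‑2H‑chromen‑2‑one | CCCCCCCc1cc(OCc2ccccc2)cc2oc(=O)cc(O)c12 | intermediate
9 | 4,7‑bis(benzyloxy)‑5‑heptyl‑2H‑chromen‑2‑one | CCCCCCCc1cc(OCc2ccccc2)cc2oc(=O)cc(OCc3ccccc3)c12 | intermediate
10 | dipotassium (2E)‑3‑(benzyloxy)‑3‑[4‑(benzyloxy)‑2‑heptyl‑6‑oxidophenyl]prop‑2‑enoate | [K+].[K+].[O-]C(=O)/C=C(/OCc1ccccc1)c1c(CCCCCCC)cc(OCc2ccccc2)cc1[O-] | intermediate
11 | (2E)‑3‑(benzyloxy)‑3‑[2,4‑bis(benzyloxy)‑6‑heptylphenyl]prop‑2‑enoic acid | OC(=O)/C=C(/OCc1ccccc1)c1c(CCCCCCC)cc(OCc2ccccc2)cc1OCc1ccccc1 | intermediate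
12 | trimethylsulfoxonium iodide | C[S+](C)(C)=O.[I-] | starting material
13 | (2E)‑3‑(benzyloxy)‑3‑[2,4‑bis(benzyloxy)‑6‑heptylphenyl]prop‑2‑enoyl chloride | ClC(=O)/C=C(/OCc1ccccc1)c1c(CCCCCCC)cc(OCc2ccccc2)cc1OCc1ccccc1 | intermediate
14 | dimethylsulfoxonium (3E)‑4‑(benzyloxy)‑4‑[2,4‑bis(benzyloxy)‑6‑heptylphenyl]‑2‑oxobut‑3‑en‑1‑ylide | C[S+](C)(=O)[CH-]C(=O)/C=C(/OCc1ccccc1)c1c(CCCCCCC)cc(OCc2ccccc2)cc1OCc1ccccc1 | intermediate
15 | 2,4‑bis(benzyloxy)‑6‑{(3E)‑4‑(benzyloxy)‑4‑[2,4‑bis(benzyloxy)‑6‑heptylphenyl]‑2‑oxobut‑3‑en‑1‑yl}benzoic acid | OC(=O)c1c(CC(=O)/C=C(/OCc2ccccc2)c2c(CCCCCCC)cc(OCc3ccccc3)cc2OCc2ccccc2)cc(OCc2ccccc2)cc1OCc1ccccc1 | intermediate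
16 | 6,8‑bis(benzyloxy)‑3‑{(E)‑2‑(benzyloxy)‑2‑[2,4‑bis(benzyloxy)‑6‑heptylphenyl]ethenyl}‑1H‑isochromen‑1‑one | O=c1oc(/C=C(/OCc3ccccc3)c3c(CCCCCCC)cc(OCc4ccccc4)cc3OCc3ccccc3)cc2cc(OCc3ccccc3)cc(OCc3ccccc3)c12 | intermediate
17 | 2‑[4‑(2‑heptyl‑4,6‑dihydroxyphenyl)‑2,4‑dioxobutyl]‑4,6‑dihydroxybenzoic acid | CCCCCCCc1cc(O)cc(O)c1C(=O)CC(=O)Cc1cc(O)cc(O)c1C(=O)O | intermediate
18 | rac‑2‑[(5‑heptyl‑2,7‑dihydroxy‑4‑oxo‑3,4‑dihydro‑2H‑chromen‑2‑yl)methyl]‑4,6‑dihydroxybenzoic acid | CCCCCCCc1cc(O)cc2c1C(=O)CC(O)(Cc1cc(O)cc(O)c1C(=O)O)O2 | intermediate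
19 | N,N‑dimethyl‑1‑phenylethan‑1‑aminium 2‑{[(2R)‑5‑heptyl‑2,7‑dihydroxy‑4‑oxo‑3,4‑dihydro‑2H‑chromen‑2‑yl]methyl}‑4,6‑dihydroxybenzoate (one amine enantiomer, its stereocentre left unspecified in the SMILES here and in step 12) | CCCCCCCc1cc(O)cc2c1C(=O)C[C@@](O)(Cc1cc(O)cc(O)c1C(=O)[O-])O2.CC([NH+](C)C)c1ccccc1 | intermediate
20 | 2‑{[(2R)‑5‑heptyl‑2,7‑dihydroxy‑4‑oxo‑3,4‑dihydro‑2H‑chromen‑2‑yl]methyl}‑4,6‑dihydroxybenzoic acid | CCCCCCCc1cc(O)cc2c1C(=O)C[C@@](O)(Cc1cc(O)cc(O)c1C(=O)O)O2 | target

## Step count and least certain steps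

Total: 13 steps. Longest linear sequence: 11 steps (steps 3 to 13); steps 1 and 2 form the short branch that joins at step 9.

**Step 12 (labelled step).** The salt may fail to crystallise or both diastereomers may co‑crystallise, epimerisation through 17 may be slower than crystallisation so that only a classical resolution results, and the amine may promote loss of water across C2–C3. Fallback, from 18 back to the route at 20: the enantiomers of 18 are separated by preparative chromatography on an immobilised polysaccharide chiral phase with an acidified eluent below room temperature. The (R) fraction is evaporated cold and crystallised to give 20, and the other fraction is left to racemise in solution and injected again. This is known practice and makes no new compound (F0).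

**Step 9 (key step).** The carboxylic acid may protonate the ylide and be O‑alkylated by the resulting sulfoxonium salt (ester formation instead of C–H alkylation), the Lewis‑acidic cationic rhodium and silver may ionise the benzyl enol ether, and lactonisation may stop at 15. Fallback, from acid chloride 13 back to the route at 18, with the benzylic carbon taken from a methyl group rather than a C–H bond:
- Purchased 2,4‑dihydroxy‑6‑methylbenzoic acid F1 is benzylated as in step 1 to benzyl 2,4‑bis(benzyloxy)‑6‑methylbenzoate F2.
- 13 is treated with N,O‑dimethylhydroxylamine hydrochloride and triethylamine to give (2E)‑3‑(benzyloxy)‑3‑[2,4‑bis(benzyloxy)‑6‑heptylphenyl]‑N‑methoxy‑N‑methylprop‑2‑enamide F3.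
- Lateral lithiation of F2 (LDA, THF, −78 °C) and acylation of the benzylic anion by F3 gives benzyl 2,4‑bis(benzyloxy)‑6‑{(3E)‑4‑(benzyloxy)‑4‑[2,4‑bis(benzyloxy)‑6‑heptylphenyl]‑2‑oxobut‑3‑en‑1‑yl}benzoate F4.
- Hydrogenolysis of F4 under the conditions of step 11 removes six benzyl groups and gives 18.

**Step 7.** Hydroxide may add at C4 and hydrolyse the vinylogous ester back to 8, the phenoxide may re‑lactonise before it is capped, and in a water‑rich medium the phenoxide may be benzylated on carbon. Fallback, from 9 back to the route at 14, bypassing 11 and 13: coumarin 9 itself is used as the acylating agent for the methylide made from 12 and KOtBu, the aryloxide being the leaving group. This gives dimethylsulfoxonium (3E)‑4‑(benzyloxy)‑4‑[4‑(benzyloxy)‑2‑heptyl‑6‑hydroxyphenyl]‑2‑oxobut‑3‑en‑1‑ylide F5, whose phenol is benzylated (BnBr, K2CO3, DMF) to 14.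

**Step 11.** The enol ether double bond may be saturated before the O–benzyl bond is cleaved, which would lead on to reduction at C4. The product may also lose water to the chromone on concentration, or settle as the lactol with the ring C carboxyl. Fallback, from 15 back to the route at 18: the enol ether is hydrolysed first with dilute aqueous acid in THF to 2,4‑bis(benzyloxy)‑6‑{4‑[2,4‑bis(benzyloxy)‑6‑heptylphenyl]‑2,4‑dioxobutyl}benzoic acid F6. With all phenols still protected no chromone can form, and hydrogenolysis of the four aryl benzyl ethers of F6 then gives 18 without an alkene in the substrate.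

**Step 6.** Because the C4 oxygen is peri to the heptyl chain, alkylation may be diverted to the lactone oxygen (a 2‑benzyloxychromone) or to C3. Fallback, from 8 back to the route at 9, with the C4–O bond made by addition–elimination instead of O‑alkylation: 8 is converted with POCl3 into 7‑(benzyloxy)‑4‑chloro‑5‑heptyl‑2H‑chromen‑2‑one F7, and sodium benzyloxide in THF displaces the chloride to give 9.

## Further compounds

F0 | step 12 | none | none
F1 | step 9 | 2,4‑dihydroxy‑6‑methylbenzoic acid | Cc1cc(O)cc(O)c1C(=O)O
F2 | step 9 | benzyl 2,4‑bis(benzyloxy)‑6‑methylbenzoate | Cc1cc(OCc2ccccc2)cc(OCc2ccccc2)c1C(=O)OCc1ccccc1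
F3 | step 9 | (2E)‑3‑(benzyloxy)‑3‑[2,4‑bis(benzyloxy)‑6‑heptylphenyl]‑N‑methoxy‑N‑methylprop‑2‑enamide | CON(C)C(=O)/C=C(/OCc1ccccc1)c1c(CCCCCCC)cc(OCc2ccccc2)cc1OCc1ccccc1
F4 | step 9 | benzyl 2,4‑bis(benzyloxy)‑6‑{(3E)‑4‑(benzyloxy)‑4‑[2,4‑bis(benzyloxy)‑6‑heptylphenyl]‑2‑oxobut‑3‑en‑1‑yl}benzoate | O=C(OCc1ccccc1)c1c(CC(=O)/C=C(/OCc2ccccc2)c2c(CCCCCCC)cc(OCc3ccccc3)cc2OCc2ccccc2)cc(OCc2ccccc2)cc1OCc1ccccc1
F5 | step 7 | dimethylsulfoxonium (3E)‑4‑(benzyloxy)‑4‑[4‑(benzyloxy)‑2‑heptyl‑6‑hydroxyphenyl]‑2‑oxobut‑3‑en‑1‑ylide | C[S+](C)(=O)[CH-]C(=O)/C=C(/OCc1ccccc1)c1c(CCCCCCC)cc(OCc2ccccc2)cc1O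
F6 | step 11 | 2,4‑bis(benzyloxy)‑6‑{4‑[2,4‑bis(benzyloxy)‑6‑heptylphenyl]‑2,4‑dioxobutyl}benzoic acid | OC(=O)c1c(CC(=O)CC(=O)c2c(CCCCCCC)cc(OCc3ccccc3)cc2OCc2ccccc2)cc(OCc2ccccc2)cc1OCc1ccccc1
F7 | step 6 | 7‑(benzyloxy)‑4‑chloro‑5‑heptyl‑2H‑chromen‑2‑one | CCCCCCCc1cc(OCc2ccccc2)cc2oc(=O)cc(Cl)c12
A1 | alternative 1 | benzyl 2,4‑bis(benzyloxy)‑6‑{4‑[2,4‑bis(benzyloxy)‑6‑heptylphenyl]‑2,4‑dioxobutyl}benzoate | CCCCCCCc1cc(OCc2ccccc2)cc(OCc2ccccc2)c1C(=O)CC(=O)Cc1cc(OCc2ccccc2)cc(OCc2ccccc2)c1C(=O)OCc1ccccc1
A2 | alternative 1 | benzyl 2,4‑bis(benzyloxy)‑6‑(bromomethyl)benzoate | BrCc1cc(OCc2ccccc2)cc(OCc2ccccc2)c1C(=O)OCc1ccccc1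
A3 | alternative 1 | 1‑[2,4‑bis(benzyloxy)‑6‑heptylphenyl]ethan‑1‑one | CCCCCCCc1cc(OCc2ccccc2)cc(OCc2ccccc2)c1C(C)=O
A4 | alternative 2 | 5‑{[7‑(benzyloxy)‑5‑heptyl‑4‑oxo‑4H‑chromen‑2‑yl]methyl}‑7‑hydroxy‑2,2‑dimethyl‑4H‑1,3‑benzodioxin‑4‑one | CCCCCCCc1cc(OCc2ccccc2)cc2oc(Cc3cc(O)cc4OC(C)(C)OC(=O)c34)cc(=O)c12
A5 | alternative 2 | 6‑{5‑[7‑(benzyloxy)‑5‑heptyl‑4‑oxo‑4H‑chromen‑2‑yl]‑2,4‑dioxopentyl}‑2,2‑dimethyl‑4H‑1,3‑dioxin‑4‑one | CCCCCCCc1cc(OCc2ccccc2)cc2oc(CC(=O)CC(=O)CC3=CC(=O)OC(C)(C)O3)cc(=O)c12
A6 | alternative 3 | benzyl 2,4‑bis(benzyloxy)‑6‑{[(2R)‑2,7‑bis(benzyloxy)‑5‑heptyl‑4‑oxo‑3,4‑dihydro‑2H‑chromen‑2‑yl]methyl}benzoate | CCCCCCCc1cc(OCc2ccccc2)cc2c1C(=O)C[C@@](OCc1ccccc1)(Cc1cc(OCc3ccccc3)cc(OCc3ccccc3)c1C(=O)OCc1ccccc1)O2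
A7 | alternative 3 | benzyl 2,4‑bis(benzyloxy)‑6‑{(2E)‑2‑(benzyloxy)‑4‑[4‑(benzyloxy)‑2‑heptyl‑6‑hydroxyphenyl]‑4‑oxobut‑2‑en‑1‑yl}benzoate | CCCCCCCc1cc(OCc2ccccc2)cc(O)c1C(=O)/C=C(/OCc1ccccc1)Cc1cc(OCc2ccccc2)cc(OCc2ccccc2)c1C(=O)OCc1ccccc1
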